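**Retrosynthetic overview**
1. Ring A is finished last: the axial 3-acetate comes from the 3-ketone (bulky hydride, acetylation in the same flask), and the ketone from reductive methylation of a 4-methyl enone, which sets the trans ring fusion and the gem-dimethyl group.
2. The C8 methylene comes from a Wittig reaction on an 8-ketone, with the enone masked as a dithiane.
3. Key step: the six-membered ring B, C9 and the side chain come from a one-carbon ring enlargement of a cyclopentanone (β-oxido carbenoid 1,2-shift of the quaternary carbon), with alkylation of the enolate it produces.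
4. The bicyclic core (ring A plus a five-membered ring) comes from an asymmetric Robinson annulation of 2-methylcyclopentane-1,3-dione with ethyl vinyl ketone; the side chain comes from an iodo ester made from an (R)-β-methyl-δ-lactone.
5. Ring order: ring A first (annulation), then ring B by 5 → 6 expansion.

Assumption: the SMILES is read as (3S,5S,9R,10S,13R), i.e. the enantio-labdane skeleton with an axial 3-acetate trans to the C10 methyl; decalin intermediates carry labdane numbering (C1–C20).

**Step 1**
Reactants: 1 2-methylcyclopentane-1,3-dione; 2 pent-1-en-3-one (ethyl vinyl ketone)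
Product: 4 (7aR)-4,7a-dimethyl-2,3,7,7a-tetrahydro-1H-indene-1,5(6H)-dione, via triketone 3 (not isolated)
Conditions: H2O, AcOH (cat.), 70 °C; then D-phenylalanine (1 equiv), (1R)-(−)-10-camphorsulfonic acid (0.5 equiv), DMF, 30 → 70 °C; recrystallise
Reagents that add atoms: none
Why: Michael addition then amino-acid-mediated Hajos–Parrish–Eder–Sauer–Wiechert aldol condensation (asymmetric Robinson annulation); the D-amino acid enamine selects one of the two enantiotopic ring carbonyls and sets the quaternary carbon (later C10) as R, the mirror image of the L-amino acid series.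

**Step 2**
Reactants: 4 (7aR)-4,7a-dimethyl-2,3,7,7a-tetrahydro-1H-indene-1,5(6H)-dione
Product: 5 (7a'R)-4',7a'-dimethyl-2',3',7',7a'-tetrahydrospiro[1,3-dithiane-2,5'-inden]-1'(6'H)-one
Conditions: HS(CH2)3SH (1.05 equiv), p-TsOH·H2O (0.2 equiv), AcOH, rt
Reagents that add atoms: propane-1,3-dithiol SCCCS
Why: Acid-catalysed dithioketalisation should take the unhindered conjugated carbonyl in preference to the neopentyl cyclopentanone (as with the Wieland–Miescher ketone), which masks the enone against organolithiums and the later methylenation without moving the double bond.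

**Step 3**
Reactants: 6 4-methyl-5,6-dihydro-2H-pyran-2-one
Product: 7 (R)-4-methyltetrahydro-2H-pyran-2-one
Conditions: Ru(OAc)2(BINAP) (1 mol%, whichever enantiomer gives the (R)-lactone), H2 (100 atm), CH2Cl2, 50 °C
Reagents that add atoms: none
Why: Ru–BINAP asymmetric hydrogenation of a β-substituted unsaturated lactone sets the methyl-bearing centre (later C13) as R; I cannot vouch for the sense of induction from memory, so the choice of ligand hand is to be settled by optical rotation against the known lactone.

**Step 4**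
Reactants: 7 (R)-4-methyltetrahydro-2H-pyran-2-one
Product: 8 methyl (S)-5-iodo-3-methylpentanoate
Conditions: NaI, Me3SiCl, MeCN, 60 °C; then MeOH, rt
Reagents that add atoms: sodium iodide [Na+].[I-]; methanol CO
Why: Me3SiI made in the flask opens the lactone by SN2 attack of iodide at the O–CH2 carbon and methanolysis gives the ω-iodo methyl ester; the stereocentre is untouched and only its descriptor changes (R to S) because iodine reverses the CIP ranking.

**Step 5**
Reactants: 5 (7a'R)-4',7a'-dimethyl-2',3',7',7a'-tetrahydrospiro[1,3-dithiane-2,5'-inden]-1'(6'H)-one; 9 dibromomethane; 8 methyl (S)-5-iodo-3-methylpentanoate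
Product: 13 (9S,10S,13R)-8-oxo-3,3-(propane-1,3-diyldisulfanediyl)-17,19-dinorlabd-4-en-15-oic acid, via lithium alkoxide 10 (not isolated), via lithium enolate 11 (not isolated), via keto ester 12 (not isolated)
Conditions: 9, lithium 2,2,6,6-tetramethylpiperidide (LiTMP), THF, −95 °C, then 5; t-BuLi (2.2 equiv), −100 → −40 °C; 8, DMPU, −40 → 0 °C; LiOH, MeOH/H2O, rt; then 1 M HCl
Reagents that add atoms: lithium hydroxide [Li+].[OH-]
Why: Proposed new method: a one-pot three-component ring enlargement–alkylation in which LiCHBr2 adds to the cyclopentanone anti to the angular methyl, Br–Li exchange gives the β-oxido carbenoid, the electron-richer quaternary carbon migrates (1,2-shift with retention, loss of LiBr) to give only the Δ8(9) enolate of the new six-membered ring B, and this regiodefined enolate is C-alkylated by primary iodide 8 in THF/DMPU before LiOH cleaves the ester and equilibrates C9 to the equatorial side chain (cis to the C10 methyl); the closest known reaction is the Nozaki–Yamamoto β-oxido carbenoid ring enlargement with trapping of the enolate by MeI or allyl bromide, which to my knowledge has not been run with an unactivated ester-bearing iodide at a neopentyl enolate carbon.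

**Step 6**
Reactants: 13 (9S,10S,13R)-8-oxo-3,3-(propane-1,3-diyldisulfanediyl)-17,19-dinorlabd-4-en-15-oic acid
Product: 14 (9R,10S,13R)-3,3-(propane-1,3-diyldisulfanediyl)-19-norlabda-4,8(17)-dien-15-oic acid
Conditions: Ph3PCH3Br (5 equiv), KOtBu (5 equiv), THF, 0 °C → reflux; acidic work-up
Reagents that add atoms: methyltriphenylphosphonium bromide C[P+](c1ccccc1)(c1ccccc1)c1ccccc1.[Br-]
Why: Wittig methylenation of the hindered 8-ketone, as in 8-oxolabdane precedent, with excess ylide to cover the carboxylate; C9 stays in its thermodynamic configuration (the descriptor changes from S to R only through CIP ranking).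

**Step 7**
Reactants: 14 (9R,10S,13R)-3,3-(propane-1,3-diyldisulfanediyl)-19-norlabda-4,8(17)-dien-15-oic acid
Product: 15 (9R,10S,13R)-3-oxo-19-norlabda-4,8(17)-dien-15-oic acid
Conditions: PhI(OCOCF3)2 (1.5 equiv), MeCN/H2O 9:1, 0 °C → rt, 15 min
Reagents that add atoms: water O
Why: Oxidative dethioketalisation (Stork–Zhao conditions) returns the conjugated enone within minutes and should leave the 1,1-disubstituted alkene and the acid alone.

**Step 8**
Reactants: 15 (9R,10S,13R)-3-oxo-19-norlabda-4,8(17)-dien-15-oic acid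
Product: 16 (5S,9R,10S,13R)-3-oxolabd-8(17)-en-15-oic acid
Conditions: Li (5 equiv), NH3(l)/THF, −78 °C; MeI (10 equiv), −78 → −33 °C; NH4Cl, then dilute HCl
Reagents that add atoms: iodomethane CI
Why: Stork reductive methylation (Birch-type enone reduction): axial protonation at C5 anti to the C10 methyl gives the trans-decalin (5S), and the C3–C4 enolate so formed is methylated at C4 to give the gem-dimethyl group, while the isolated alkene and the carboxylate are inert.

**Step 9**
Reactants: 16 (5S,9R,10S,13R)-3-oxolabd-8(17)-en-15-oic acid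
Product: 18 (3S,5S,9R,10S,13R)-3-acetoxylabd-8(17)-en-15-oic acid, via dilithium salt 17 (not isolated)
Conditions: LiBH(s-Bu)3 (3 equiv), THF, −78 °C; then Ac2O (8 equiv), DMAP (0.3 equiv), −78 °C → rt; aqueous NaHCO3, then dilute HCl
Reagents that add atoms: acetic anhydride CC(=O)OC(C)=O
Why: The bulky hydride attacks the neopentyl 3-ketone from the equatorial side (as with 3-oxo-4,4-dimethyl triterpenoids) to give the axial 3S alkoxide, cis to H5 and trans to the C10 methyl, which is acetylated in the flask, and the mixed anhydride formed at C15 is hydrolysed on work-up.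

**Compound list**
1 | 2-methylcyclopentane-1,3-dione | CC1C(=O)CCC1=O | starting material
2 | pent-1-en-3-one (ethyl vinyl ketone) | C=CC(=O)CC | starting material
3 | 2-methyl-2-(3-oxopentyl)cyclopentane-1,3-dione | CCC(=O)CCC1(C)C(=O)CCC1=O | intermediate
4 | (7aR)-4,7a-dimethyl-2,3,7,7a-tetrahydro-1H-indene-1,5(6H)-dione | C[C@@]12CCC(=O)C(C)=C1CCC2=O | intermediate
5 | (7a'R)-4',7a'-dimethyl-2',3',7',7a'-tetrahydrospiro[1,3-dithiane-2,5'-inden]-1'(6'H)-one | C[C@@]12CCC3(SCCCS3)C(C)=C1CCC2=O | intermediate
6 | 4-methyl-5,6-dihydro-2H-pyran-2-one | CC1=CC(=O)OCC1 | starting material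
7 | (R)-4-methyltetrahydro-2H-pyran-2-one | C[C@@H]1CCOC(=O)C1 | intermediate
8 | methyl (S)-5-iodo-3-methylpentanoate | ICC[C@@H](C)CC(=O)OC | intermediate
9 | dibromomethane | BrCBr | starting material
10 | lithium (1'R,7a'R)-1'-(dibromomethyl)-4',7a'-dimethyl-1',2',3',6',7',7a'-hexahydrospiro[1,3-dithiane-2,5'-inden]-1'-olate (alkoxide cis to the angular methyl) | [Li]O[C@]1(C(Br)Br)CCC2=C(C)C3(SCCCS3)CC[C@@]12C | intermediate
11 | lithium (4a'S)-1',4a'-dimethyl-3',4',7',8'-tetrahydro-4a'H-spiro[1,3-dithiane-2,2'-naphthalen]-6'-olate (Δ8(9) enolate in labdane numbering) | [Li]OC1=C[C@]2(C)CCC3(SCCCS3)C(C)=C2CC1 | intermediate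
12 | methyl (10S,13R)-8-oxo-3,3-(propane-1,3-diyldisulfanediyl)-17,19-dinorlabd-4-en-15-oate (C9 epimers) | O=C1CCC2=C(C)C3(SCCCS3)CC[C@@]2(C)C1CC[C@@H](C)CC(=O)OC | intermediate
13 | (9S,10S,13R)-8-oxo-3,3-(propane-1,3-diyldisulfanediyl)-17,19-dinorlabd-4-en-15-oic acid (side chain equatorial, cis to the C10 methyl) | O=C1CCC2=C(C)C3(SCCCS3)CC[C@@]2(C)[C@@H]1CC[C@@H](C)CC(=O)O | intermediate
14 | (9R,10S,13R)-3,3-(propane-1,3-diyldisulfanediyl)-19-norlabda-4,8(17)-dien-15-oic acid | C=C1CCC2=C(C)C3(SCCCS3)CC[C@@]2(C)[C@@H]1CC[C@@H](C)CC(=O)O | intermediate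
15 | (9R,10S,13R)-3-oxo-19-norlabda-4,8(17)-dien-15-oic acid | C=C1CCC2=C(C)C(=O)CC[C@@]2(C)[C@@H]1CC[C@@H](C)CC(=O)O | intermediate
16 | (5S,9R,10S,13R)-3-oxolabd-8(17)-en-15-oic acid | C=C1CC[C@@H]2C(C)(C)C(=O)CC[C@@]2(C)[C@@H]1CC[C@@H](C)CC(=O)O | intermediate
17 | dilithium salt of (3S,5S,9R,10S,13R)-3-hydroxylabd-8(17)-en-15-oic acid | C=C1CC[C@@H]2C(C)(C)[C@@H](O[Li])CC[C@@]2(C)[C@@H]1CC[C@@H](C)CC(=O)O[Li] | intermediate
18 | (3S,5S,9R,10S,13R)-3-acetoxylabd-8(17)-en-15-oic acid | C=C1CC[C@@H]2C(C)(C)[C@@H](OC(C)=O)CC[C@@]2(C)[C@@H]1CC[C@@H](C)CC(=O)O | target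

**Step count**
Total: 9 steps. Longest linear sequence: 7 steps (1 → 18 through steps 1, 2, 5, 6, 7, 8, 9; the branch 6 → 18 through steps 3–9 is also 7).

**Steps most likely to fail**

Step 5 (the proposed new step). The weak point is C-alkylation of the hindered neopentyl enolate 11 by an unactivated iodide; proton transfer, O-alkylation or attack on the ester could compete. The fallback uses known chemistry and replaces the alkylation by an aldol addition. It sets out from 5 and 8 and comes back at 13. Kornblum oxidation of 8 (DMSO, NaHCO3, 100 °C) gives methyl (R)-3-methyl-5-oxopentanoate F1. Thioketal 5 is ring-enlarged as before (LiCHBr2, then t-BuLi; Nozaki–Yamamoto), and enolate 11 is trapped at −78 °C with F1 to give the β-hydroxy ketone methyl (10S,13R)-11-hydroxy-8-oxo-3,3-(propane-1,3-diyldisulfanediyl)-17,19-dinorlabd-4-en-15-oate F2. Dehydration with the Burgess reagent gives the exocyclic enone methyl (10R,13R)-8-oxo-3,3-(propane-1,3-diyldisulfanediyl)-17,19-dinorlabda-4,9(11)-dien-15-oate F3. Conjugate reduction with [(Ph3P)CuH]6 gives keto ester 12, and LiOH in MeOH/H2O gives 13 with C9 equilibrated.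

Step 6. Methylenation of the hindered, enolisable 8-ketone next to the substituted C9 may stall in the presence of the carboxylate. The fallback is a two-stage Peterson olefination; it sets out from 13 and comes back at 14. Me3SiCH2Li with CeCl3 (THF, −78 °C, excess to cover the acid) adds to the ketone to give the β-hydroxysilane (9S,10S,13R)-8-hydroxy-3,3-(propane-1,3-diyldisulfanediyl)-17-(trimethylsilyl)-19-norlabd-4-en-15-oic acid F4. KH in THF then brings about syn-elimination to 14.

Step 8. The reductively formed tetrasubstituted enolate may be protonated or over-methylated at C2 instead of giving the quaternary C4 cleanly. The fallback separates reduction from alkylation; it sets out from 15 and comes back at 16. After Li/NH3 reduction the ammonia is removed and the enolate is trapped with Me3SiCl/Et3N to give trimethylsilyl (5S,9R,10S,13R)-3-(trimethylsilyloxy)-19-norlabda-3,8(17)-dien-15-oate F5. Benzyltrimethylammonium fluoride and MeI in THF (Kuwajima–Nakamura alkylation of the naked enolate) methylate C4 and the carboxylate together, giving methyl (5S,9R,10S,13R)-3-oxolabd-8(17)-en-15-oate F6. LiOH in MeOH/H2O then gives 16.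

**Further compounds**
F1 | step 5 | methyl (R)-3-methyl-5-oxopentanoate | O=CC[C@@H](C)CC(=O)OC
F2 | step 5 | methyl (10S,13R)-11-hydroxy-8-oxo-3,3-(propane-1,3-diyldisulfanediyl)-17,19-dinorlabd-4-en-15-oate (C9 and C11 epimers) | O=C1CCC2=C(C)C3(SCCCS3)CC[C@@]2(C)C1C(O)C[C@@H](C)CC(=O)OC
F3 | step 5 | methyl (10R,13R)-8-oxo-3,3-(propane-1,3-diyldisulfanediyl)-17,19-dinorlabda-4,9(11)-dien-15-oate (E/Z mixture) | O=C1CCC2=C(C)C3(SCCCS3)CC[C@@]2(C)C1=CC[C@@H](C)CC(=O)OC
F4 | step 6 | (9S,10S,13R)-8-hydroxy-3,3-(propane-1,3-diyldisulfanediyl)-17-(trimethylsilyl)-19-norlabd-4-en-15-oic acid (C8 epimers) | C[Si](C)(C)CC1(O)CCC2=C(C)C3(SCCCS3)CC[C@@]2(C)[C@@H]1CC[C@@H](C)CC(=O)O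
F5 | step 8 | trimethylsilyl (5S,9R,10S,13R)-3-(trimethylsilyloxy)-19-norlabda-3,8(17)-dien-15-oate | C=C1CC[C@@H]2C(C)=C(O[Si](C)(C)C)CC[C@@]2(C)[C@@H]1CC[C@@H](C)CC(=O)O[Si](C)(C)C
F6 | step 8 | methyl (5S,9R,10S,13R)-3-oxolabd-8(17)-en-15-oate | C=C1CC[C@@H]2C(C)(C)C(=O)CC[C@@]2(C)[C@@H]1CC[C@@H](C)CC(=O)OC
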